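## Analysis of the target

- The target is a 5-methylcoumarin whose O4 carries an (E)-3-methylpent-2-enyl chain (C1' at oxygen to C5') that ends at C2 of a 1,3,3-trimethyl-7-oxabicyclo[2.2.1]heptane.
- The bicycle holds the only three stereocentres, C1 (R), C2 (S) and C4 (S). C1 and C4 are tied together by the O7 bridge, so only two elements are independent: the absolute sense of the bridge and the exo placing of the C2 chain (syn to O7).
- C2 lies between two fully substituted carbons, the methyl- and oxygen-bearing bridgehead C1 and the gem-dimethyl carbon C3, so every bond made at or next to C2 is sterically slowed.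
- The 4-alkoxycoumarin is a vinylogous carbonate: it opens with hydroxide or alkoxide, and its allyl aryl ether ionises with acid and undergoes Claisen rearrangement on heating. The C2'=C3' olefin must be E and cannot survive a hydrogenation, and the bridge can ionise at tertiary C1 under strong acid.
- The main difficulty is that the saturated ether bicycle has no functional handle for late introduction of asymmetry, so the absolute configuration has to arise in the ring-forming event itself.
- The strategy rests on reading the ring C1–C6 with O7 as a hydrogenated furan–alkene adduct. C1, C6, C5, C4 and O7 map onto 2-methylfuran, and C2–C3 onto an alkene whose C3 end is a cyclopropylidene carbon, the cyclopropane serving as latent gem-dimethyl.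

## Retrosynthetic reasoning

**O4–C1' bond.** The ether is cut last, giving allylic alcohol 14 and 4-hydroxy-5-methylcoumarin 16. This keeps the base-, acid- and heat-sensitive coumarin ether out of all earlier steps and makes the route convergent. The forward Mitsunobu reaction has to alkylate O4 and not C3 or the lactone carbonyl oxygen.

**Coumarin ring.** 16 is cut at C2–C3 and O1–C2 to the acetophenone 15 plus a one-carbon carbonyl unit. The aryl methyl of 15 is already in the right place for C5.

**C2'=C3' bond.** 14 comes from ester 13 by reduction, and 13 from methyl ketone 12 by a phosphonate olefination that brings in C2' and C1'. Cutting here uses the C3' methyl as the ketone methyl, so the forward step only has to favour the E isomer.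

**C4'–C5' bond.** 12 comes from enone 11 by saturation, and 11 from aldehyde 10 by olefination at C5'. The cut is made as an olefin because carbonyl addition is the only reliable way to form a bond next to the congested C2. The hydrogenation is placed here, before C2'=C3' exists.

**Oxidation level at C5'.** Aldehyde 10 goes back through alcohol 9 to ester 8, the oxidation state a cycloaddition delivers directly.

**C3 methyls and C5–C6.** The two methyls of 8 are joined to the cyclopropane of 7 (forward: hydrogenolysis of the distal bond). 7 comes from alkene 6 by hydrogenation, which also locks the adduct against cycloreversion.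

**C1–C2 and C3–C4 (key).** 6 is cut to 2-methylfuran 5 and ethyl cyclopropylideneacetate 4. No other pair of cuts removes both bonds flanking C2, both rings and all three stereocentres at once. The forward reaction must control regiochemistry (methyl next to ester), the face of 4 that is attacked, and exo orientation.

**Dienophile.** 4 is cut at its C=C bond to the cyclopropanone equivalent 1 (through hemiacetal 3) and the stabilised ylide 2.

## Alternatives that were turned down

**Alternative 1: transannular iodoetherification.**
- Disconnection: the C4–O7 bond.
- Forward key step: an electrophilic iodine source activates C4=C5 of cyclohexenol A2, the tertiary C1 hydroxyl attacks C4 across the ring, and iodo ether A1 results with iodine endo at C5.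
- For: the anti addition is irreversible and needs no catalyst design. After deiodination and ketal removal A1 gives ketone 12 directly, so the chain steps 5 to 8 of the chosen route are not needed. On reliability of the key step this alternative is stronger.
- Against: A2 already holds the C1 carbinol and the neighbouring C2 chain in a cis relationship and in absolute form. That pair must be built in an open-chain diene before a ring-closing metathesis that has to close beside the gem-dimethyl carbon. Oxygen must attack the neopentyl C4 from a boat-like conformer, and two clean-up steps follow.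
- Comparison: the hard stereochemical problem is moved, not solved. The chosen route makes both rings and all three stereocentres in one step from two achiral partners, each available in at most one step.

**Alternative 2: zirconium-catalysed methylalumination.**
- Disconnection: C3'–CH3 and C2'–C1'.
- Forward key step: alkyne A4 undergoes syn methylalumination and the alkenyl metal, as its ate complex, is trapped by a one-carbon electrophile to give allylic alcohol A3 (identical with 14).
- For: syn carbometalation fixes the E geometry almost completely. On this point it is stronger than the olefination of ketone 12 in step 9, which is expected to give some Z isomer.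
- Against: it is a side-chain step. It says nothing about the oxygen bridge or the three stereocentres, all of which must already be present in A4, and it uses a pyrophoric reagent on late material.
- Comparison: it cannot carry the synthesis. The chosen strategy addresses the bicycle and keeps this chemistry in reserve as the fallback for step 9.

**Alternative 3: allylsilane closure onto an oxolane oxocarbenium ion.**
- Disconnection: the C1–C2 bond.
- Forward key step: a silyl triflate ionises cyclic ketal A6 at C1 and the tethered (E)-allylsilane attacks through C2, giving vinyl bicycle A5.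
- For: only one stereocentre (C4) is needed beforehand and it dictates C1 through the bridge. The gem-dimethyl group is present from the start, so no masking or hydrogenolysis is needed, and the closure is irreversible. On these points it is stronger.
- Against: a two-atom tether must reach across the same five-membered ring that carries the cation, a strained bridging closure. It competes with proton loss to an enol ether and with protodesilylation. The exo or endo placing of the vinyl group depends on small differences between transition-state shapes with no chance of correction. A5 still needs a long elongation from a hindered vinyl group, and A6 itself needs several steps.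
- Comparison: the diastereoselectivity risk is of the same kind as in the cycloaddition, but the precursor is longer to make. The chosen route puts its single large risk on two compounds that are trivial to obtain.

Key step: step 2

Remark on locants: the bicycle is numbered as in the target (C1 methyl bridgehead, C2, C3, C4 bridgehead, C5, C6, O7), also for the spiro compounds; the side chain runs from C1' (OCH2) to C5' (on C2).

Assumption: the sense of induction of the oxazaborolidinium catalyst on ester 4 is taken from the usual α-C–H···O binding picture of acrylates, which is assumed to place the shielding aryl group of the (R)-proline-derived catalyst over the α-Si face; if the first adduct shows the opposite sense, the (S) catalyst is used and nothing else changes.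

## Route

Step 1
Reactants: 1 (1-ethoxycyclopropoxy)trimethylsilane; 2 ethyl (triphenylphosphoranylidene)acetate
Product: 4 ethyl 2-cyclopropylideneacetate, via 1-ethoxycyclopropan-1-ol 3 (not isolated)
Conditions: MeOH, rt, evaporate; then 2, PhCO2H (cat.), toluene, 85 °C
Reagents that add atoms: none
Why: Wittig olefination of a masked cyclopropanone: methanolysis frees hemiacetal 3, which under benzoic acid catalysis hands the strained ketone to the stabilised ylide; this is the established way to alkyl cyclopropylideneacetates and creates no stereocentre.

Step 2
Reactants: 4 ethyl 2-cyclopropylideneacetate; 5 2-methylfuran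
Product: 6 ethyl (1R,2S,4S)-1-methylspiro[7-oxabicyclo[2.2.1]hept-5-ene-3,1'-cyclopropane]-2-carboxylate (CO2Et exo, syn to O7)
Conditions: 5 (5 equiv), (R)-1-(2-methylphenyl)-3,3-diphenyltetrahydro-1H,3H-pyrrolo[1,2-c][1,3,2]oxazaborole (20 mol%), (CF3SO2)2NH (18 mol%), CH2Cl2, −78 → −40 °C; Et3N at −78 °C, cold chromatography
Reagents that add atoms: none
Why: Proposed new method: the boron-bound ester reacts in a concerted but asynchronous π4s+π2s cycloaddition in which the free furan terminus (future C4) bonds first to the cyclopropylidene carbon (future C3) and the methyl-bearing terminus (future C1) then closes onto the α-carbon (future C2); the closest known reaction types are the oxazaborolidinium-catalysed Diels–Alder reaction of furans with acrylates and the uncatalysed high-pressure addition of cyclopropylideneacetates to furans, which have not been combined. Both new rings, the cyclohexene C1–C6 and the oxolane O7–C1–C2–C3–C4, are closed by this single suprafacial bond pair, with no separate ring-closing event. Rehybridisation of the cyclopropylidene carbon releases the extra strain of the exocyclic double bond, which should let a fully substituted dienophile terminus react and should make the adduct less prone to revert than that of an isopropylidene ester. Regiochemistry follows from the largest HOMO coefficient at the free α-position of 5 meeting the β-carbon of 4 and from avoiding two adjacent quaternary centres. C2 is set by the catalyst, whose aryl group has to cover the α-Si face of bound 4 so that the furan adds to the α-Re face, while C1 and C4, tied to each other by the bridge, are set relative to C2 by the exo orientation. Exo selectivity cannot come from full equilibration, because the enantiomeric adducts are isoenergetic and a complete equilibrium is racemic; the step instead relies on the endo isomer cycloreverting on the catalyst much faster than the exo isomer, so that at −40 °C material drains into an exo adduct whose configuration was fixed kinetically, and on quenching before the exo adduct starts to revert. Residual endo isomer, formed on the same dienophile face and therefore of opposite bridgehead configuration, is removed by chromatography, and 6 is hydrogenated at once.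

Step 3
Reactants: 6 exo cycloadduct
Product: 7 ethyl (1R,2S,4S)-1-methylspiro[7-oxabicyclo[2.2.1]heptane-3,1'-cyclopropane]-2-carboxylate
Conditions: H2 (1 atm), 5% Pd/C, EtOAc, 0 °C → rt
Reagents that add atoms: none
Why: Heterogeneous hydrogenation of the strained bridge alkene from the exo face is fast under conditions that leave the cyclopropane, the ester and the C–O bonds alone; it removes the diene unit needed for cycloreversion and creates no stereocentre.

Step 4
Reactants: 7 saturated spirocyclopropane ester
Product: 8 ethyl (1R,2S,4S)-1,3,3-trimethyl-7-oxabicyclo[2.2.1]heptane-2-carboxylate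
Conditions: H2 (4 atm), PtO2, AcOH, rt → 50 °C
Reagents that add atoms: none
Why: Catalytic hydrogenolysis of a spirocyclopropane over platinum cleaves the bond between the two least substituted carbons, here the exposed CH2–CH2 bond opposite C3, so both carbons end as methyl groups on C3; the two bonds to C3 are shielded by C2 and C4, and no stereocentre is touched.

Step 5
Reactants: 8 gem-dimethyl ester
Product: 9 [(1R,2R,4S)-1,3,3-trimethyl-7-oxabicyclo[2.2.1]heptan-2-yl]methanol (CH2OH exo; the descriptor at C2 changes by priority only)
Conditions: LiAlH4, THF, 0 °C → rt; aq. NaOH work-up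
Reagents that add atoms: none
Why: Hydride reduction of an ester to the primary alcohol; no enolate is formed, so C2 keeps its configuration and the bridge oxygen cannot be eliminated.

Step 6
Reactants: 9 primary alcohol
Product: 10 (1R,2S,4S)-1,3,3-trimethyl-7-oxabicyclo[2.2.1]heptane-2-carbaldehyde
Conditions: Dess–Martin periodinane, CH2Cl2, rt
Reagents that add atoms: none
Why: Dess–Martin oxidation stops at the aldehyde under nearly neutral conditions; the exo aldehyde is also the thermodynamically preferred epimer, so adventitious enolisation would not change C2.

Step 7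
Reactants: 10 aldehyde
Product: 11 (3E)-4-[(1R,2S,4S)-1,3,3-trimethyl-7-oxabicyclo[2.2.1]heptan-2-yl]but-3-en-2-one
Conditions: (MeO)2P(O)CH2C(O)CH3, NaH, THF, 0 → 50 °C
Reagents that add atoms: dimethyl (2-oxopropyl)phosphonate, COP(=O)(CC(C)=O)OC
Why: Horner–Wadsworth–Emmons olefination; the small, strongly nucleophilic phosphonate anion is preferred to a stabilised phosphorane because the aldehyde is flanked by C1 and C3, and the stabilised reagent gives the E enone.

Step 8
Reactants: 11 enone
Product: 12 4-[(1R,2S,4S)-1,3,3-trimethyl-7-oxabicyclo[2.2.1]heptan-2-yl]butan-2-one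
Conditions: H2 (1 atm), 10% Pd/C, EtOAc, rt
Reagents that add atoms: none
Why: Catalytic hydrogenation of the conjugated C4'=C5' bond, the only alkene present at this stage, is faster than ketone reduction.

Step 9
Reactants: 12 methyl ketone
Product: 13 ethyl (2E)-3-methyl-5-[(1R,2S,4S)-1,3,3-trimethyl-7-oxabicyclo[2.2.1]heptan-2-yl]pent-2-enoate
Conditions: (EtO)2P(O)CH2CO2Et, NaH, THF, 0 °C → reflux; chromatographic removal of the Z isomer
Reagents that add atoms: triethyl phosphonoacetate, CCOC(=O)CP(=O)(OCC)OCC
Why: Horner–Wadsworth–Emmons olefination of a methyl ketone; the E isomer should predominate because the ester avoids the larger C4' substituent in the oxaphosphetane, and the minor Z isomer is separable here or after step 10.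

Step 10
Reactants: 13 E enoate
Product: 14 (2E)-3-methyl-5-[(1R,2S,4S)-1,3,3-trimethyl-7-oxabicyclo[2.2.1]heptan-2-yl]pent-2-en-1-ol
Conditions: i-Bu2AlH, CH2Cl2, −78 °C; aq. potassium sodium tartrate
Reagents that add atoms: none
Why: 1,2-Reduction of the conjugated ester by i-Bu2AlH at low temperature gives the allylic alcohol without changing the olefin geometry or touching the oxygen bridge.

Step 11
Reactants: 15 1-(2-hydroxy-6-methylphenyl)ethanone
Product: 16 4-hydroxy-5-methyl-2H-chromen-2-one
Conditions: NaH, (EtO)2CO, toluene, 110 °C; then aq. HCl
Reagents that add atoms: diethyl carbonate, CCOC(=O)OCC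
Why: Claisen-type C-acylation of the acetyl group by diethyl carbonate followed by lactonisation onto the phenoxide is the standard route to 4-hydroxycoumarins; the aryl methyl ends at C5.

Step 12
Reactants: 14 allylic alcohol; 16 4-hydroxy-5-methylcoumarin
Product: 17 5-methyl-4-{[(2E)-3-methyl-5-[(1R,2S,4S)-1,3,3-trimethyl-7-oxabicyclo[2.2.1]heptan-2-yl]pent-2-en-1-yl]oxy}-2H-chromen-2-one
Conditions: PPh3, DIAD, THF, 0 °C → rt
Reagents that add atoms: none
Why: Mitsunobu etherification: the acidic 4-hydroxyl is a competent pronucleophile and the primary allylic oxyphosphonium is displaced at C1' in an SN2 sense, so the E olefin and the remote stereocentres are untouched; neutral, cold conditions spare the lactone and avoid Claisen rearrangement.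

## Compound list

1 | (1-ethoxycyclopropoxy)trimethylsilane | CCOC1(CC1)O[Si](C)(C)C | starting material
2 | ethyl (triphenylphosphoranylidene)acetate | CCOC(=O)C=P(c1ccccc1)(c1ccccc1)c1ccccc1 | starting material
3 | 1-ethoxycyclopropan-1-ol | CCOC1(O)CC1 | intermediate
4 | ethyl 2-cyclopropylideneacetate | CCOC(=O)C=C1CC1 | intermediate
5 | 2-methylfuran | Cc1ccco1 | starting material
6 | ethyl (1R,2S,4S)-1-methylspiro[7-oxabicyclo[2.2.1]hept-5-ene-3,1'-cyclopropane]-2-carboxylate | CCOC(=O)[C@H]1C2(CC2)[C@@H]3C=C[C@@]1(C)O3 | intermediate
7 | ethyl (1R,2S,4S)-1-methylspiro[7-oxabicyclo[2.2.1]heptane-3,1'-cyclopropane]-2-carboxylate | CCOC(=O)[C@H]1C2(CC2)[C@@H]3CC[C@@]1(C)O3 | intermediate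
8 | ethyl (1R,2S,4S)-1,3,3-trimethyl-7-oxabicyclo[2.2.1]heptane-2-carboxylate | CCOC(=O)[C@H]1C(C)(C)[C@@H]2CC[C@@]1(C)O2 | intermediate
9 | [(1R,2R,4S)-1,3,3-trimethyl-7-oxabicyclo[2.2.1]heptan-2-yl]methanol | OC[C@H]1C(C)(C)[C@@H]2CC[C@@]1(C)O2 | intermediate
10 | (1R,2S,4S)-1,3,3-trimethyl-7-oxabicyclo[2.2.1]heptane-2-carbaldehyde | O=C[C@H]1C(C)(C)[C@@H]2CC[C@@]1(C)O2 | intermediate
11 | (3E)-4-[(1R,2S,4S)-1,3,3-trimethyl-7-oxabicyclo[2.2.1]heptan-2-yl]but-3-en-2-one | CC(=O)/C=C/[C@H]1C(C)(C)[C@@H]2CC[C@@]1(C)O2 | intermediate
12 | 4-[(1R,2S,4S)-1,3,3-trimethyl-7-oxabicyclo[2.2.1]heptan-2-yl]butan-2-one | CC(=O)CC[C@H]1C(C)(C)[C@@H]2CC[C@@]1(C)O2 | intermediate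
13 | ethyl (2E)-3-methyl-5-[(1R,2S,4S)-1,3,3-trimethyl-7-oxabicyclo[2.2.1]heptan-2-yl]pent-2-enoate | CCOC(=O)/C=C(\C)CC[C@H]1C(C)(C)[C@@H]2CC[C@@]1(C)O2 | intermediate
14 | (2E)-3-methyl-5-[(1R,2S,4S)-1,3,3-trimethyl-7-oxabicyclo[2.2.1]heptan-2-yl]pent-2-en-1-ol | OC/C=C(\C)CC[C@H]1C(C)(C)[C@@H]2CC[C@@]1(C)O2 | intermediate
15 | 1-(2-hydroxy-6-methylphenyl)ethanone | CC(=O)c1c(C)cccc1O | starting material
16 | 4-hydroxy-5-methyl-2H-chromen-2-one | Cc1cccc2oc(=O)cc(O)c12 | intermediate
17 | 5-methyl-4-{[(2E)-3-methyl-5-[(1R,2S,4S)-1,3,3-trimethyl-7-oxabicyclo[2.2.1]heptan-2-yl]pent-2-en-1-yl]oxy}-2H-chromen-2-one | C/C(=C\COc1cc(=O)oc2cccc(C)c12)CC[C@H]1C(C)(C)[C@@H]2CC[C@@]1(C)O2 | target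

## Step count and least certain steps

Total step count: 12. Longest linear sequence: 11 (steps 1 to 10 and step 12; step 11 is a one-step branch).

**Step 2 (key step, proposed new method).**
- What may go wrong: the furan may add in a conjugate (Friedel–Crafts) sense and lose a proton before closing the second bond. The Lewis acid may open the allylic, cyclopropylcarbinyl oxygen bridge. The ethyl ester may turn over too slowly on the catalyst. Facial or exo selectivity may be low, or cycloreversion of the exo adduct may erode the enantiomeric purity.
- Fallback (known chemistry, from 4 and 5, returning at 7): 4 and excess 5 are combined without any acid at 10 to 12 kbar and room temperature, the known mode for cyclopropylideneacetates and furans. The racemic exo adduct, racemic ethyl 1-methylspiro[7-oxabicyclo[2.2.1]hept-5-ene-3,1'-cyclopropane]-2-carboxylate F1, is separated from the endo isomer, which reverts to 4 and 5 on gentle warming and is recycled. Hydrogenation over Pd/C gives the racemic saturated ester F2, and LiOH in aqueous THF gives the racemic acid F3. The acid is resolved by crystallising the 1-phenylethylammonium salt of the (1R,2S,4S) acid F4 (the enantiomer of the amine is chosen so that this salt is the less soluble one). Aqueous HCl liberates (1R,2S,4S)-1-methylspiro[7-oxabicyclo[2.2.1]heptane-3,1'-cyclopropane]-2-carboxylic acid F5, and EtI with K2CO3 in DMF gives 7.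

**Step 7.**
- What may go wrong: addition to the aldehyde may be slow because C5' is flanked by C1 and C3, leaving time for enolisation and loss of the bridge oxygen by β-elimination.
- Fallback (from 10, returning at 11): the lithium enolate of acetone (LDA, THF, −78 °C) adds to 10 to give the aldol 4-hydroxy-4-[(1R,2R,4S)-1,3,3-trimethyl-7-oxabicyclo[2.2.1]heptan-2-yl]butan-2-one F6 as a carbinol mixture. Mesylation and elimination (MsCl, Et3N, CH2Cl2) then give 11.

**Step 9.**
- What may go wrong: poor E/Z selectivity in the olefination of a methyl ketone, with loss of material on separation.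
- Fallback (from 12, returning at 14, bypassing 13): kinetic enolisation at the methyl group (LDA, −78 °C) and trapping with ClP(O)(OEt)2 give the enol phosphate diethyl 4-[(1R,2S,4S)-1,3,3-trimethyl-7-oxabicyclo[2.2.1]heptan-2-yl]but-1-en-2-yl phosphate F7. Further LDA eliminates it to the terminal alkyne (1R,2S,4S)-2-(but-3-yn-1-yl)-1,3,3-trimethyl-7-oxabicyclo[2.2.1]heptane F8. Me3Al with catalytic Cp2ZrCl2 in CH2Cl2 adds syn to give the (E)-alkenylalane dimethyl[(1E)-2-methyl-4-[(1R,2S,4S)-1,3,3-trimethyl-7-oxabicyclo[2.2.1]heptan-2-yl]but-1-en-1-yl]alumane F9, which as its n-BuLi ate complex is trapped with paraformaldehyde to give 14 with the E geometry fixed by the syn addition.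

**Step 12.**
- What may go wrong: alkylation at C3 or at the lactone carbonyl oxygen in place of O4, helped by the peri methyl group, and allylic transposition (SN2′).
- Fallback (from 16 and 14, returning at 17): the bond is made from the other side. 16 is converted with POCl3 into 4-chloro-5-methyl-2H-chromen-2-one F10, and the sodium alkoxide of 14 (NaH, THF, 0 °C) displaces chloride at C4 by addition–elimination, which can only give the O4 ether.

## Further compounds

F1 | step 2 | racemic ethyl (1R*,2S*,4S*)-1-methylspiro[7-oxabicyclo[2.2.1]hept-5-ene-3,1'-cyclopropane]-2-carboxylate (one enantiomer drawn) | CCOC(=O)[C@H]1C2(CC2)[C@@H]3C=C[C@@]1(C)O3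
F2 | step 2 | racemic ethyl (1R*,2S*,4S*)-1-methylspiro[7-oxabicyclo[2.2.1]heptane-3,1'-cyclopropane]-2-carboxylate (one enantiomer drawn) | CCOC(=O)[C@H]1C2(CC2)[C@@H]3CC[C@@]1(C)O3
F3 | step 2 | racemic (1R*,2S*,4S*)-1-methylspiro[7-oxabicyclo[2.2.1]heptane-3,1'-cyclopropane]-2-carboxylic acid (one enantiomer drawn) | OC(=O)[C@H]1C2(CC2)[C@@H]3CC[C@@]1(C)O3
F4 | step 2 | 1-phenylethylammonium (1R,2S,4S)-1-methylspiro[7-oxabicyclo[2.2.1]heptane-3,1'-cyclopropane]-2-carboxylate (one amine enantiomer, its stereocentre left unspecified in the SMILES) | [O-]C(=O)[C@H]1C2(CC2)[C@@H]3CC[C@@]1(C)O3.CC([NH3+])c1ccccc1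
F5 | step 2 | (1R,2S,4S)-1-methylspiro[7-oxabicyclo[2.2.1]heptane-3,1'-cyclopropane]-2-carboxylic acid | OC(=O)[C@H]1C2(CC2)[C@@H]3CC[C@@]1(C)O3
F6 | step 7 | 4-hydroxy-4-[(1R,2R,4S)-1,3,3-trimethyl-7-oxabicyclo[2.2.1]heptan-2-yl]butan-2-one (carbinol mixture) | CC(=O)CC(O)[C@H]1C(C)(C)[C@@H]2CC[C@@]1(C)O2
F7 | step 9 | diethyl 4-[(1R,2S,4S)-1,3,3-trimethyl-7-oxabicyclo[2.2.1]heptan-2-yl]but-1-en-2-yl phosphate | CCOP(=O)(OCC)OC(=C)CC[C@H]1C(C)(C)[C@@H]2CC[C@@]1(C)O2
F8 | step 9 | (1R,2S,4S)-2-(but-3-yn-1-yl)-1,3,3-trimethyl-7-oxabicyclo[2.2.1]heptane | C#CCC[C@H]1C(C)(C)[C@@H]2CC[C@@]1(C)O2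
F9 | step 9 | dimethyl[(1E)-2-methyl-4-[(1R,2S,4S)-1,3,3-trimethyl-7-oxabicyclo[2.2.1]heptan-2-yl]but-1-en-1-yl]alumane | C[Al](C)/C=C(\C)CC[C@H]1C(C)(C)[C@@H]2CC[C@@]1(C)O2
F10 | step 12 | 4-chloro-5-methyl-2H-chromen-2-one | Cc1cccc2oc(=O)cc(Cl)c12
A1 | alternative 1 | (1R,2S,4R,5R)-5-iodo-1,3,3-trimethyl-2-[2-(2-methyl-1,3-dioxolan-2-yl)ethyl]-7-oxabicyclo[2.2.1]heptane (iodine endo) | CC1(CC[C@H]2C(C)(C)[C@@H]3[C@H](I)C[C@@]2(C)O3)OCCO1
A2 | alternative 1 | (1R,6S)-1,5,5-trimethyl-6-[2-(2-methyl-1,3-dioxolan-2-yl)ethyl]cyclohex-3-en-1-ol | CC1(CC[C@H]2C(C)(C)C=CC[C@@]2(C)O)OCCO1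
A3 | alternative 2 | (2E)-3-methyl-5-[(1R,2S,4S)-1,3,3-trimethyl-7-oxabicyclo[2.2.1]heptan-2-yl]pent-2-en-1-ol | OC/C=C(\C)CC[C@H]1C(C)(C)[C@@H]2CC[C@@]1(C)O2
A4 | alternative 2 | (1R,2S,4S)-2-(but-3-yn-1-yl)-1,3,3-trimethyl-7-oxabicyclo[2.2.1]heptane | C#CCC[C@H]1C(C)(C)[C@@H]2CC[C@@]1(C)O2
A5 | alternative 3 | (1R,2S,4S)-2-ethenyl-1,3,3-trimethyl-7-oxabicyclo[2.2.1]heptane (vinyl exo) | C=C[C@H]1C(C)(C)[C@@H]2CC[C@@]1(C)O2
A6 | alternative 3 | trimethyl{(2E)-4-methyl-4-[(2S)-5-methoxy-5-methyloxolan-2-yl]pent-2-en-1-yl}silane (anomeric mixture) | C[Si](C)(C)C/C=C/C(C)(C)[C@@H]1CCC(C)(OC)O1
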